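## Retrosynthetic overview

1. Target 19 ⇒ isopropenyl diene 17 + but-3-en-2-one: the enone arm is completed last by cross-metathesis.
2. 17 ⇒ enone 15: the last ring methyl and the 1,3-diene come from the enone carbonyl (MeLi addition, 1,4-dehydration).
3. 15 ⇒ α′-bromo enone 12 + isopropenyl Grignard 13: a pinacol-type 1,2-alkenyl shift with inversion at C6 puts the alkenyl group cis to the pyranone (key step).
4. 12 ⇒ (S)-enone 10 ⇒ prochiral 1,6-diyne 8: the carbocycle and the quaternary stereocenter come from a desymmetrising hydrative aldol cyclisation.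
5. 8 ⇒ 6-ethylpyranone 5 + two 3-bromoprop-1-yne ⇒ pentan-3-one + methylmalonyl dichloride: the pyranone ring is formed first, the cyclohexene ring second.

Assumption: 2-methylpropanedioyl dichloride (2) and bromo(prop-1-en-2-yl)magnesium (13, 0.5 M in THF) are bought as such.

## Route

Step 1
Reactants: 1 pentan-3-one; 2 2-methylpropanedioyl dichloride
Product: 4 6-ethyl-4-hydroxy-3,5-dimethyl-2H-pyran-2-one, via silyl enol ether 3 (not isolated)
Conditions: Me3SiOTf (1.0 equiv), Et3N (1.0 equiv), Et2O, 0 °C; Et2O layer decanted from Et3NH·OTf; then 2, −78 °C to rt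
Reagents that add atoms: trimethylsilyl trifluoromethanesulfonate, C[Si](C)(C)OS(=O)(=O)C(F)(F)F (silyl group of 3 only)
Why: C-acylation of the silyl enol ether by one acid chloride, then lactonisation of the β-diketo acid chloride through its enol oxygen (Effenberger pyranone synthesis), gives the 4-hydroxy-2-pyranone with no stereocenter.

Step 2
Reactants: 4 6-ethyl-4-hydroxy-3,5-dimethyl-2H-pyran-2-one
Product: 5 6-ethyl-2-methoxy-3,5-dimethyl-4H-pyran-4-one
Conditions: MeOTf, CH2Cl2, rt; aq. NaHCO3
Reagents that add atoms: methyl trifluoromethanesulfonate, COS(=O)(=O)C(F)(F)F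
Why: The hard methylating agent alkylates the lactone carbonyl oxygen of the hydroxypyranone, and loss of the proton gives the α-methoxy-γ-pyranone (regioselective O-methylation).

Step 3
Reactants: 5 6-ethyl-2-methoxy-3,5-dimethyl-4H-pyran-4-one; 6 3-bromoprop-1-yne
Product: 7 2-methoxy-3,5-dimethyl-6-(pent-4-yn-2-yl)-4H-pyran-4-one (racemic)
Conditions: LiN(SiMe3)2 (1.1 equiv), THF, −78 °C; 6 (1.2 equiv), −78 to 0 °C; aq. NH4Cl
Reagents that add atoms: none
Why: The ethyl CH2 is the vinylogous acidic position of the pyranone, so the base gives the extended enolate, which is C-alkylated at the exocyclic carbon (enolate alkylation, SN2); the new stereocenter is formed racemic and is erased in the next step.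

Step 4
Reactants: 7 2-methoxy-3,5-dimethyl-6-(pent-4-yn-2-yl)-4H-pyran-4-one (racemic); 6 3-bromoprop-1-yne
Product: 8 2-methoxy-3,5-dimethyl-6-(4-methylhepta-1,6-diyn-4-yl)-4H-pyran-4-one
Conditions: LiN(SiMe3)2 (2.2 equiv), THF, −78 °C; 6 (1.3 equiv), −78 to 0 °C; H2O
Reagents that add atoms: none
Why: One equivalent of base takes the acetylenic proton and the second the vinylogous methine proton; the soft extended-enolate carbon, not the lithium acetylide, is alkylated (enolate C-alkylation, SN2) to give the quaternary carbon, which is achiral because both arms are the same, and the water quench reprotonates the alkyne.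

Step 5
Reactants: 8 2-methoxy-3,5-dimethyl-6-(4-methylhepta-1,6-diyn-4-yl)-4H-pyran-4-one
Product: 10 (5S)-5-(6-methoxy-3,5-dimethyl-4-oxo-4H-pyran-2-yl)-3,5-dimethylcyclohex-2-en-1-one, via diketone 9 (not isolated)
Conditions: Ph3PAuNTf2 (2 mol %), H2O (6 equiv), 1,4-dioxane, 60 °C; then 9-amino-9-deoxy-epi-quinine (20 mol %), CF3CO2H (40 mol %), 40 °C
Reagents that add atoms: water, O
Why: Proposed new method: monovalent-gold π-activation hydrates both terminal alkynes (Markovnikov) to the prochiral 2,6-diketone 9, the chiral primary amine then forms an enamine on one of the two enantiotopic acetonyl arms, which closes onto the other ketone through a hydrogen-bonded chair-like transition state that tells methyl from pyranonyl at the quaternary carbon, and dehydration gives the (S)-enone (the sense of induction is assigned by analogy, and the quinidine-derived pseudoenantiomeric amine is used instead if the antipode forms); the closest known reaction types are the racemic gold-catalysed hydrative cyclisation of 1,6-diynes to 3-methylcyclohex-2-enones and the primary-amine-catalysed desymmetrising aldol condensation of 4-monosubstituted heptane-2,6-diones, neither shown in one flask nor at a fully substituted prochiral carbon.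

Step 6
Reactants: 10 (5S)-5-(6-methoxy-3,5-dimethyl-4-oxo-4H-pyran-2-yl)-3,5-dimethylcyclohex-2-en-1-one
Product: 12 (5R,6R)-6-bromo-5-(6-methoxy-3,5-dimethyl-4-oxo-4H-pyran-2-yl)-3,5-dimethylcyclohex-2-en-1-one, via silyl dienol ether 11 (not isolated)
Conditions: LiN(iPr)2, THF, −78 °C; Me3SiCl; then N-bromosuccinimide, THF, −78 °C
Reagents that add atoms: N-bromosuccinimide, O=C1CCC(=O)N1Br; chlorotrimethylsilane, C[Si](C)(C)Cl (silyl group of 11 only)
Why: Kinetic deprotonation at the α′-CH2 (C6) gives the cross-conjugated silyl dienol ether, which is brominated at C6 on the face anti to the bulky pyranone of the neighbouring quaternary carbon (electrophilic α-halogenation of a silyl enol ether), so Br ends trans to the pyranone.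

Step 7
Reactants: 12 (5R,6R)-6-bromo-5-(6-methoxy-3,5-dimethyl-4-oxo-4H-pyran-2-yl)-3,5-dimethylcyclohex-2-en-1-one; 13 bromo(prop-1-en-2-yl)magnesium
Product: 15 (5S,6S)-5-(6-methoxy-3,5-dimethyl-4-oxo-4H-pyran-2-yl)-3,5-dimethyl-6-(prop-1-en-2-yl)cyclohex-2-en-1-one, via bromohydrin magnesium alkoxide 14 (not isolated)
Conditions: 13 (1.2 equiv), THF, −78 °C; then PhMe, 70 °C
Reagents that add atoms: none
Why: The Grignard reagent adds to the ketone anti to the C–Br bond (Cornforth/Felkin–Anh) to give the cis-bromohydrin salt 14 with the isopropenyl group antiperiplanar to C–Br, and on warming this group migrates to C6 with loss of bromide and inversion there (pinacol-type 1,2-alkenyl shift of a halohydrin magnesium salt, Tiffeneau rearrangement), which places it cis to the pyranone, the more hindered face, and restores the enone.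

Step 8
Reactants: 15 (5S,6S)-5-(6-methoxy-3,5-dimethyl-4-oxo-4H-pyran-2-yl)-3,5-dimethyl-6-(prop-1-en-2-yl)cyclohex-2-en-1-one
Product: 17 2-methoxy-3,5-dimethyl-6-[(1S,6R)-1,3,5-trimethyl-6-(prop-1-en-2-yl)cyclohexa-2,4-dien-1-yl]-4H-pyran-4-one, via tertiary allylic alcohol 16 (not isolated)
Conditions: MeLi, THF, −78 °C; H2O; then camphorsulfonic acid (5 mol %), CH2Cl2, 0 °C
Reagents that add atoms: methyllithium, [Li]C
Why: 1,2-Addition of MeLi to the enone (anti to the C6 isopropenyl group) and acid-catalysed 1,4-dehydration (E1 through the 1,3-dimethylallyl cation) give the ring diene, the proton being lost from C4 because the C6–H lies in the nodal plane of the cation when the isopropenyl group sits pseudoaxial to avoid allylic strain with the new methyl; both stereocenters are untouched and the carbinol center disappears.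

Step 9
Reactants: 17 2-methoxy-3,5-dimethyl-6-[(1S,6R)-1,3,5-trimethyl-6-(prop-1-en-2-yl)cyclohexa-2,4-dien-1-yl]-4H-pyran-4-one; 18 but-3-en-2-one
Product: 19 2-methoxy-3,5-dimethyl-6-[(1S,6S)-1,3,5-trimethyl-6-[(2E)-4-oxopent-2-en-2-yl]cyclohexa-2,4-dien-1-yl]-4H-pyran-4-one
Conditions: second-generation Hoveyda–Grubbs catalyst RuCl2(SIMes)(=CH-C6H4-2-OiPr) (10 mol %), 18 (5 equiv), CH2Cl2, 40 °C
Reagents that add atoms: none
Why: Olefin cross-metathesis of the 1,1-disubstituted alkene with the electron-poor vinyl ketone gives the trisubstituted (E)-enone under thermodynamic control, while the trisubstituted ring alkenes and the pyranone do not react with the ruthenium carbene; the ring stereocenters are not touched (the C6 descriptor changes from R to S only through priorities).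

## Compound list

1 | pentan-3-one | CCC(=O)CC | starting material
2 | 2-methylpropanedioyl dichloride | CC(C(Cl)=O)C(Cl)=O | starting material
3 | trimethyl(pent-2-en-3-yloxy)silane (E/Z mixture) | CC=C(CC)O[Si](C)(C)C | intermediate
4 | 6-ethyl-4-hydroxy-3,5-dimethyl-2H-pyran-2-one | CCc1oc(=O)c(C)c(O)c1C | intermediate
5 | 6-ethyl-2-methoxy-3,5-dimethyl-4H-pyran-4-one | CCc1oc(OC)c(C)c(=O)c1C | intermediate
6 | 3-bromoprop-1-yne | C#CCBr | starting material
7 | 2-methoxy-3,5-dimethyl-6-(pent-4-yn-2-yl)-4H-pyran-4-one (racemic) | C#CCC(C)c1oc(OC)c(C)c(=O)c1C | intermediate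
8 | 2-methoxy-3,5-dimethyl-6-(4-methylhepta-1,6-diyn-4-yl)-4H-pyran-4-one | C#CCC(C)(CC#C)c1oc(OC)c(C)c(=O)c1C | intermediate
9 | 2-methoxy-3,5-dimethyl-6-(4-methyl-2,6-dioxoheptan-4-yl)-4H-pyran-4-one | CC(=O)CC(C)(CC(C)=O)c1oc(OC)c(C)c(=O)c1C | intermediate
10 | (5S)-5-(6-methoxy-3,5-dimethyl-4-oxo-4H-pyran-2-yl)-3,5-dimethylcyclohex-2-en-1-one | COc1oc([C@@]2(C)CC(C)=CC(=O)C2)c(C)c(=O)c1C | intermediate
11 | 2-methoxy-3,5-dimethyl-6-[(1S)-1,3-dimethyl-5-(trimethylsilyloxy)cyclohexa-3,5-dien-1-yl]-4H-pyran-4-one | COc1oc([C@@]2(C)CC(C)=CC(O[Si](C)(C)C)=C2)c(C)c(=O)c1C | intermediate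
12 | (5R,6R)-6-bromo-5-(6-methoxy-3,5-dimethyl-4-oxo-4H-pyran-2-yl)-3,5-dimethylcyclohex-2-en-1-one (Br trans to the pyranone) | COc1oc([C@@]2(C)CC(C)=CC(=O)[C@@H]2Br)c(C)c(=O)c1C | intermediate
13 | bromo(prop-1-en-2-yl)magnesium, CH2=C(CH3)MgBr | CC(=C)[Mg]Br | starting material
14 | bromomagnesium (1R,5R,6R)-6-bromo-5-(6-methoxy-3,5-dimethyl-4-oxo-4H-pyran-2-yl)-3,5-dimethyl-1-(prop-1-en-2-yl)cyclohex-2-en-1-olate (O cis to Br) | COc1oc([C@@]2(C)CC(C)=C[C@@](O[Mg]Br)(C(C)=C)[C@@H]2Br)c(C)c(=O)c1C | intermediate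
15 | (5S,6S)-5-(6-methoxy-3,5-dimethyl-4-oxo-4H-pyran-2-yl)-3,5-dimethyl-6-(prop-1-en-2-yl)cyclohex-2-en-1-one | COc1oc([C@@]2(C)CC(C)=CC(=O)[C@H]2C(C)=C)c(C)c(=O)c1C | intermediate
16 | (1R,5S,6S)-5-(6-methoxy-3,5-dimethyl-4-oxo-4H-pyran-2-yl)-1,3,5-trimethyl-6-(prop-1-en-2-yl)cyclohex-2-en-1-ol | COc1oc([C@@]2(C)CC(C)=C[C@@](C)(O)[C@H]2C(C)=C)c(C)c(=O)c1C | intermediate
17 | 2-methoxy-3,5-dimethyl-6-[(1S,6R)-1,3,5-trimethyl-6-(prop-1-en-2-yl)cyclohexa-2,4-dien-1-yl]-4H-pyran-4-one | COc1oc([C@@]2(C)C=C(C)C=C(C)[C@H]2C(C)=C)c(C)c(=O)c1C | intermediate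
18 | but-3-en-2-one | CC(=O)C=C | starting material
19 | 2-methoxy-3,5-dimethyl-6-[(1S,6S)-1,3,5-trimethyl-6-[(2E)-4-oxopent-2-en-2-yl]cyclohexa-2,4-dien-1-yl]-4H-pyran-4-one | COc1oc([C@@]2(C)C=C(C)C=C(C)[C@H]2/C(C)=C/C(C)=O)c(C)c(=O)c1C | target

## Step count and risks

Total step count: 9. Longest linear sequence: 9 (fully linear).

The three steps most likely to fail:

Step 5 (the proposed new step). The amine may be held by the gold catalyst, may attack the methoxypyranone, or may give low ee at a fully substituted prochiral carbon. Fallback with known chemistry: set out from diyne 8 and run the known racemic gold-catalysed hydrative cyclisation (Ph3PAuCH3, CH3SO3H, aqueous MeOH, 70 °C) to racemic 5-(6-methoxy-3,5-dimethyl-4-oxo-4H-pyran-2-yl)-3,5-dimethylcyclohex-2-en-1-one F1. Separate the enantiomers by preparative chiral supercritical-fluid chromatography; the (S)-enantiomer is 10, where the route is rejoined.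

Step 7. The conformer of 14 in which the isopropenyl group is antiperiplanar to C–Br has that group 1,3-diaxial to the pyranone. Ring contraction by migration of the ring vinyl carbon, epoxide formation from the minor trans-bromohydrin, or enolisation and bromine–magnesium exchange of 12 by the Grignard reagent may therefore compete. Fallback: set out from enone 10 and alkenylate its kinetic lithium enolate at C6 with 2-bromoprop-1-ene under zerovalent-palladium catalysis (LiN(SiMe3)2, Pd2(dba)3, P(tBu)3, THF; ketone α-alkenylation). After an equilibrating work-up this gives mainly the trans epimer (5S,6R)-5-(6-methoxy-3,5-dimethyl-4-oxo-4H-pyran-2-yl)-3,5-dimethyl-6-(prop-1-en-2-yl)cyclohex-2-en-1-one F2; any cis epimer formed is 15 already. Deprotonation with LiN(iPr)2 at −78 °C and kinetic protonation with 2,6-di-tert-butylphenol from the face anti to the pyranone epimerises C6 and gives 15.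

Step 8. The allyl cation may lose the C6 proton instead, giving a C1=C6 triene and destroying the stereocenter, or a methyl proton, giving exocyclic dienes. Fallback: set out from 15 and make the extended (thermodynamic) silyl dienol ether with Me3SiCl, Et3N, DMF, 80 °C: 2-methoxy-3,5-dimethyl-6-[(1S,6S)-1,3-dimethyl-6-(prop-1-en-2-yl)-5-(trimethylsilyloxy)cyclohexa-2,4-dien-1-yl]-4H-pyran-4-one F3. Convert it with CsF and PhNTf2 in 1,2-dimethoxyethane into (5S,6S)-5-(6-methoxy-3,5-dimethyl-4-oxo-4H-pyran-2-yl)-3,5-dimethyl-6-(prop-1-en-2-yl)cyclohexa-1,3-dien-1-yl trifluoromethanesulfonate F4. Negishi methylation (Pd(PPh3)4, Me2Zn, THF) then gives 17.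

Further compounds
F1 | step 5 | racemic 5-(6-methoxy-3,5-dimethyl-4-oxo-4H-pyran-2-yl)-3,5-dimethylcyclohex-2-en-1-one | COc1oc(C2(C)CC(C)=CC(=O)C2)c(C)c(=O)c1C
F2 | step 7 | (5S,6R)-5-(6-methoxy-3,5-dimethyl-4-oxo-4H-pyran-2-yl)-3,5-dimethyl-6-(prop-1-en-2-yl)cyclohex-2-en-1-one | COc1oc([C@@]2(C)CC(C)=CC(=O)[C@@H]2C(C)=C)c(C)c(=O)c1C
F3 | step 8 | 2-methoxy-3,5-dimethyl-6-[(1S,6S)-1,3-dimethyl-6-(prop-1-en-2-yl)-5-(trimethylsilyloxy)cyclohexa-2,4-dien-1-yl]-4H-pyran-4-one | COc1oc([C@@]2(C)C=C(C)C=C(O[Si](C)(C)C)[C@H]2C(C)=C)c(C)c(=O)c1C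
F4 | step 8 | (5S,6S)-5-(6-methoxy-3,5-dimethyl-4-oxo-4H-pyran-2-yl)-3,5-dimethyl-6-(prop-1-en-2-yl)cyclohexa-1,3-dien-1-yl trifluoromethanesulfonate | COc1oc([C@@]2(C)C=C(C)C=C(OS(=O)(=O)C(F)(F)F)[C@H]2C(C)=C)c(C)c(=O)c1C
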